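## Structural features

The target 44 consists of three 2-arylchromane (flavan) units, each with a phloroglucinol-derived ring A, a pyran ring C and a catechol ring B. The upper and middle units are epicatechin units (2R,3R; 2,3-cis) joined by a C–C bond from C4 of the upper unit to C8 of the middle unit, the C4 substituent standing trans to the C3 hydroxyl (4β). The middle unit carries at its own C4, again trans to C3–OH, an ether oxygen whose other partner is C4 of the lower unit. The lower unit is a flavan-3,4-diol of the mirror-image series (2S,3S) in which the C2 aryl group, the C3 hydroxyl and the C4 oxygen are all cis. The nine stereocentres therefore form three contiguous C2–C3–C4 triads, two of one absolute sense and one of the other. Fragile elements are the dibenzylic C4–O–C4 ether (each C4–O bond ionises readily under acid), the acid-cleavable interflavan bond, and the free polyphenols (oxidation, base-induced epimerisation at C2). The real difficulties are the fully substituted ring A of the middle unit (interflavan bond at C8 and not C6, pyran oxygen O1 and not O5) and the hindered ether, which must be formed with defined configuration on both sides without carbon alkylation of the electron-rich rings. The key step exploits the pattern of that middle ring A: the carbon bearing O1 (C8a) lies between C8 (bonded to C4 of the upper unit) and C4a (bonded to the C4–C3–C2 chain), with oxygen at C7 and C5 and hydrogen at C6, which is the pattern produced by a 4-substituted 3-alkoxycyclobutenone and a siloxyalkyne.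

## Logic of the disconnections

44 is traced to 43 by removing fifteen O-benzyl groups; no skeletal bond is cut. Benzyl ethers tolerate DDQ, Lewis acids, organolithium reagents and heat and leave under neutral hydrogenolysis. The demand on the last step is that the central C4–O–C4 ether outlasts the benzyl ethers.

43 is cut at the bond between C4 of the middle unit and the ether oxygen, giving 36 and 42. A C4 cation of a 2,3-cis flavan is captured anti to C3–OBn, which is the configuration needed on the middle unit. The all-cis array of the lower unit cannot arise from cation capture and must arrive intact in 42. The gain is a dimer plus a monomer. The demand is an irreversible, non-acidic activation, because O-alkylation is kinetically preferred but acid would reverse it in favour of carbon alkylation of ring A.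

36 goes back through 35 to 34 (C4–S and C4–O replaced by C4–H) and 34 to 32 (benzyl for silyl at O5). This postpones C4 activation until ring C of the middle unit exists. The demand is that hydride abstraction occurs at the CH2 group of the lower half and not at the doubly benzylic C4–H of the upper half.

32 is opened at O1–C2 of the middle pyran to 31 and further to its silyl ether 30. The closure must invert C2, so the open chain needs the anti (erythro) arrangement of the C2 and C3 oxygens, and the only free phenol must be O1.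

30 is cut across ring A of the middle unit at C8a–C4a and C5–C6, giving 12 and 25. This removes an aromatic ring, leaves two fragments of similar size, and settles C8 versus C6 and O1 versus O5 by construction. The demand is that the thermal cascade tolerate a bulky substituent at C4 of the cyclobutenone.

12 comes from 11 by alkoxy exchange, and 11 from 7 and 8 by cutting the two ring bonds formed when the ketene 10 adds to the alkyne. 7 comes from 6 and this from 4 and 5 by cutting the bond between C4 of the flavan and the acetate carbon, which must form trans to C3–OBn. 4 leads back through 3 and 2 to 1.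

25 comes from 23 by cutting the C–O bond at the alkyne terminus. 23 comes from 22 and 21, where the carbinol stereocentre must be set anti to the benzyloxy carbon. 21 is cut at the aryl–carbonyl bond into 18 and 19; 18 comes from 17, which is cut at the C3–C4 bond into 15 and 16; 15 is cut at the N-acyl bond into 13 and 14. The auxiliary sets the future C3; the chelation-controlled reduction sets the future C2. An anti diol derivative is not available from syn-dihydroxylation of an E-alkene, hence this route.

42 comes from 41 (C4–H bond, hydride anti to C3–OBn), 41 from 40 and 39 by C4 oxidation, and 39 through 38 to 37. 37 already holds C2 and C3 in the required mirror-image series, which an achiral flavonol could supply only through an added enantioselective step.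

## Other disconnections considered

Alternative 1: The cut is the C4–C4a bond of the upper pyran ring in the decabenzyl dimer A1 (the same compound as 34). In the forward direction the benzylic carbinol A2 would be ionised by a Lewis acid. In A2 the carbinol carbon is attached to C8 of an intact penta-O-benzylepicatechin, and the chain carries C3–OBn and, at C2, the 3,5-dibenzyloxyphenyl ether. The cation would be captured by the ortho carbon of the aryl ether (Friedel–Crafts alkylation), closing the upper pyran.
- In its favour: the aryl ether is symmetric, so the closure has no regiochemical choice. The middle unit comes ready-made from epicatechin, whose C8 can be functionalised selectively by halogenation and metalation, so the 6/8 question is answered as firmly as in the chosen plan (equal on this point). The middle unit needs no new stereocontrol (better on this point).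
- Against it here: the closure creates the C4 stereocentre in an SN1 step, so 4β depends on the facial bias of C3–OBn on a crowded cation. The same acid can ionise the C2–OAr bond of A2, a benzylic aryl ether of an electron-rich ring, and erase C2. A2 also needs its C2 aryl ether set by an intermolecular substitution at the same kind of electron-rich benzylic carbinol that the chosen plan closes intramolecularly.
- Comparison: both plans deliver the same dimer and share the end game. The chosen key step is a neutral pericyclic cascade that creates no stereocentre, whereas this one is an ionic step that must create one. The step counts are expected to be close.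

Alternative 2: The cut is the C3=C4 double bond of the lower pyran ring in the chromene A3; the inter-unit oxygen enters the step as the alkoxy oxygen of an ester. In the forward direction the ester A4, the 2-(1-arylallyloxy)-4,6-dibenzyloxybenzoate of the dimeric 4β-alcohol, would be treated with a titanium alkylidene (for example from TiCl4, Zn, PbCl2, CH2Br2 and TMEDA). Methylenation of the ester carbonyl and ring-closing metathesis with the allyl terminus would give the six-membered 4-alkoxy-2H-chromene.
- In its favour: the hindered C–O bond between the units is made by acylating an alcohol, not by capturing a cation, so the reversibility and competing carbon alkylation that burden step 26 do not arise (better on this point). C2 of the lower unit can be brought in as a defined allylic aryl ether.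
- Against it here: after ring closure, H must be added to C4 and OH to C3 so that both oxygens and the aryl group end up cis. This is a net anti addition across an enol ether and cannot be had from hydroboration. C4 then becomes a stereocentre at a carbon that is both benzylic and an ether carbon. The dimeric 4β-alcohol still has to be made by oxidation of 34 (equal on this point). An excess of a Lewis-acidic titanium reagent must be tolerated by fifteen benzyl ethers and a crowded ester.
- Comparison: this disconnection concerns the ether end of the molecule, so it competes with steps 19 to 26 and not with the key step. It leaves two stereocentres of the lower unit to be set late on the assembled trimer, where the chosen plan takes them from the chiral pool. It is longer after its key step.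

Alternative 3: The cuts are C4a–C4 and O1–C2 of the middle pyran ring in A5. In the forward direction the hub phenol A6 (the pentabenzylepicatechin-4β-yl derivative of 3,5-dibenzyloxyphenol) would be converted into its bromomagnesium phenoxide. This adds through its one free ortho carbon to the aldehyde of the cis-epoxy aldehyde A7; the phenoxide then opens the epoxide at the benzylic carbon with inversion, closing the pyran as a 2,3-cis flavan-3,4-diol.
- In its favour: two bonds, the ring and the 2,3-cis relationship arise in one operation from two large fragments (better in convergence and step count). The C4 oxygen needed for the ether bond is delivered by the aldehyde, so no C–H oxidation of a dimer is required (better on this point). The C4 epimers are harmless because C4 is ionised afterwards (equal).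
- Against it here: A6 must be made by carbon alkylation of 3,5-dibenzyloxyphenol with the C4 cation, which can occur between OH and OBn or between the two OBn groups, so the regiochemical question is moved and not removed. A7 is an epoxide on an electron-rich benzylic carbon, hard to obtain enantiopure in the cis series and prone to open by ionisation, which would leak to the 2,3-trans isomer. The magnesium phenoxide of a phenol flanked by the bulky flavanyl group must still chelate the aldehyde.
- Comparison: the chosen plan fixes C8 versus C6 and O1 versus O5 by the way ring A is built, whereas this one relies on selectivity in an aromatic substitution. The chosen key step touches no stereocentre, whereas this one sets C2 by an SN2 opening that must outrun SN1. In step economy this alternative is the shorter.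

Key step: step 15

Remarks on the chemistry:
- (+)-Epicatechin (2S,3S) is taken to be purchasable.
- The sp3 ring carbon of 11 and 12 forms as both epimers, which converge in step 15.
- The chain silyl ether is triethylsilyl so that step 16 spares the aryl triisopropylsilyl ether.

## Steps

Step 1
Reactants: 1 (−)-epicatechin
Product: 2 5,7,3',4'-tetra-O-benzyl-(−)-epicatechin
Conditions: BnBr, K2CO3, DMF, 0 °C → rt
Reagents that add atoms: benzyl bromide, BrCc1ccccc1
Why: Williamson etherification: K2CO3 deprotonates only the four phenols, so the secondary C3 hydroxyl stays free and the C2 and C3 configurations of the chiral pool are retained.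

Step 2
Reactants: 2 5,7,3',4'-tetra-O-benzyl-(−)-epicatechin
Product: 3 3,5,7,3',4'-penta-O-benzyl-(−)-epicatechin
Conditions: NaH, BnBr, Bu4NI (cat.), DMF, 0 °C → rt
Reagents that add atoms: benzyl bromide, BrCc1ccccc1
Why: Williamson etherification of the remaining secondary alcohol through its sodium alkoxide; with all phenols capped there is no pathway for base-induced opening of ring C, so C2 is not epimerised.

Step 3
Reactants: 3 3,5,7,3',4'-penta-O-benzyl-(−)-epicatechin
Product: 4 4β-(2-ethoxyethoxy)-penta-O-benzylepicatechin (C4–O trans to C3–OBn)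
Conditions: DDQ, 2-ethoxyethanol, CH2Cl2, rt
Reagents that add atoms: 2-ethoxyethanol, CCOCCO
Why: DDQ abstracts hydride from C4, the benzylic position of the 5,7-dioxygenated ring A, and the cation is captured by the alcohol on the face anti to the axial C3–OBn (oxidative benzylic etherification), giving the 3,4-trans ether with a chelating leaving group.

Step 4
Reactants: 4 4β-(2-ethoxyethoxy)-penta-O-benzylepicatechin, 5 1-(tert-butyldimethylsilyloxy)-1-methoxyethene
Product: 6 methyl 2-(penta-O-benzylepicatechin-4β-yl)acetate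
Conditions: Me3SiOSO2CF3 (0.3 equiv), CH2Cl2, −78 °C
Reagents that add atoms: none
Why: Mukaiyama-type alkylation: the silyl triflate ionises the 4β-alkoxy group and the silyl ketene acetal attacks the C4 cation anti to C3–OBn, which sets the 4β C–C bond that later becomes the interflavan C4–C8 bond.

Step 5
Reactants: 6 methyl 2-(penta-O-benzylepicatechin-4β-yl)acetate
Product: 7 2-(penta-O-benzylepicatechin-4β-yl)acetic acid
Conditions: LiOH, THF/MeOH/H2O, 40 °C; then dilute aq. HCl
Reagents that add atoms: lithium hydroxide, [Li+].[OH-]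
Why: Saponification of an unhindered methyl ester; the perbenzylated flavan has no base-sensitive site.

Step 6
Reactants: 7 2-(penta-O-benzylepicatechin-4β-yl)acetic acid, 8 ethoxyacetylene
Product: 11 3-ethoxy-4-(penta-O-benzylepicatechin-4β-yl)cyclobut-2-en-1-one (both epimers at the ring carbon), via acid chloride 9 (not isolated), via ketene 10 (not isolated)
Conditions: 1-chloro-N,N,2-trimethylprop-1-en-1-amine, CH2Cl2, 0 °C → rt; then 8 (5 equiv), Et3N (slow addition), CH2Cl2, 0 °C → rt
Reagents that add atoms: none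
Why: The α-chloroenamine gives the acid chloride without HCl or an iminium species that could attack ring A; Et3N then generates the monosubstituted ketene, which undergoes [2+2] cycloaddition with the ynol ether, carbonyl carbon to the terminal alkyne carbon, to give the 3-alkoxy-4-substituted cyclobutenone. The new ring stereocentre is uncontrolled and is erased in step 15.

Step 7
Reactants: 11 3-ethoxy-4-(penta-O-benzylepicatechin-4β-yl)cyclobut-2-en-1-one
Product: 12 3-benzyloxy-4-(penta-O-benzylepicatechin-4β-yl)cyclobut-2-en-1-one (both epimers at the ring carbon)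
Conditions: BnOH (10 equiv), pyridinium p-toluenesulfonate (cat.), 5 Å molecular sieves, toluene, 45 °C
Reagents that add atoms: benzyl alcohol, OCc1ccccc1
Why: Acid-catalysed transetherification of a vinylogous ester by addition–elimination at C3, driven by removal of ethanol; the O–C1=C2–C3 system is never interrupted, so the flavanyl group stays at C4, and the temperature is well below that of ring opening.

Step 8
Reactants: 13 (S)-4-benzyloxazolidin-2-one, 14 (benzyloxy)acetyl chloride
Product: 15 (S)-4-benzyl-3-[(benzyloxy)acetyl]oxazolidin-2-one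
Conditions: n-BuLi, THF, −78 °C; then 14, −78 → 0 °C
Reagents that add atoms: none
Why: N-Acylation of the lithiated oxazolidinone by the acid chloride, the standard preparation of an N-glycolyl imide.

Step 9
Reactants: 15 (S)-4-benzyl-3-[(benzyloxy)acetyl]oxazolidin-2-one, 16 propargyl bromide
Product: 17 (S)-4-benzyl-3-[(R)-2-(benzyloxy)pent-4-ynoyl]oxazolidin-2-one
Conditions: NaN(SiMe3)2, THF, −78 °C; then 16 (4 equiv), −78 → −45 °C
Reagents that add atoms: none
Why: Evans asymmetric alkylation: the chelated (Z)-sodium enolate is attacked by the propargylic halide on the face away from the C4 benzyl group, which sets the (R) benzyloxy-bearing carbon, the future C3 of the middle unit.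

Step 10
Reactants: 17 (S)-4-benzyl-3-[(R)-2-(benzyloxy)pent-4-ynoyl]oxazolidin-2-one
Product: 18 (R)-2-(benzyloxy)-N-methoxy-N-methylpent-4-ynamide
Conditions: MeNH(OMe)·HCl, AlMe3, CH2Cl2, −10 °C → rt; then dilute aq. HCl
Reagents that add atoms: N,O-dimethylhydroxylamine hydrochloride, CNOC.Cl
Why: Aminolysis by the dimethylaluminium amide of N,O-dimethylhydroxylamine attacks the exocyclic carbonyl, giving the Weinreb amide and releasing the auxiliary without touching the α-stereocentre.

Step 11
Reactants: 18 (R)-2-(benzyloxy)-N-methoxy-N-methylpent-4-ynamide, 19 4-bromo-1,2-bis(benzyloxy)benzene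
Product: 21 (R)-2-(benzyloxy)-1-[3,4-bis(benzyloxy)phenyl]pent-4-yn-1-one, via arylmagnesium bromide 20 (not isolated)
Conditions: 19, Mg, THF, rt; then 18 (0.4 equiv relative to 20), THF, −20 → 0 °C; aq. NH4Cl
Reagents that add atoms: none
Why: Grignard addition to a Weinreb amide stops at the chelated tetrahedral intermediate, so the aryl ketone forms only on work-up and the α-benzyloxy centre is not enolised; one equivalent of the Grignard reagent is consumed by the alkyne C–H, which is restored on work-up.

Step 12
Reactants: 21 (R)-2-(benzyloxy)-1-[3,4-bis(benzyloxy)phenyl]pent-4-yn-1-one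
Product: 22 (1S,2R)-2-(benzyloxy)-1-[3,4-bis(benzyloxy)phenyl]pent-4-yn-1-ol
Conditions: Zn(BH4)2, Et2O, −30 °C; aq. NH4Cl
Reagents that add atoms: none
Why: Chelation-controlled reduction: zinc bridges the carbonyl and the α-benzyloxy oxygen and hydride enters from the side of the α-hydrogen, which should give the anti alcohol. This sets the future C2 of the middle unit opposite to its final configuration, as needed for closure with inversion.

Step 13
Reactants: 22 (1S,2R)-2-(benzyloxy)-1-[3,4-bis(benzyloxy)phenyl]pent-4-yn-1-ol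
Product: 23 triethylsilyl ether of 22, (1S,2R)-2-(benzyloxy)-1-[3,4-bis(benzyloxy)phenyl]-1-(triethylsilyloxy)pent-4-yne
Conditions: Et3SiOSO2CF3, 2,6-lutidine, CH2Cl2, −78 → 0 °C
Reagents that add atoms: triethylsilyl trifluoromethanesulfonate, CC[Si](CC)(CC)OS(=O)(=O)C(F)(F)F
Why: Silylation of the secondary alcohol; triethylsilyl is chosen so that it can later be removed under buffered fluoride conditions that leave an aryl triisopropylsilyl ether intact.

Step 14
Reactants: 23 triethylsilyl ether of 22
Product: 25 (4R,5S)-4-(benzyloxy)-5-[3,4-bis(benzyloxy)phenyl]-5-(triethylsilyloxy)-1-(triisopropylsilyloxy)pent-1-yne, via lithium ynolate 24 (not isolated)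
Conditions: n-BuLi, THF, −78 °C; LiOOt-Bu (from t-BuOOH and LiN(SiMe3)2), −78 → 0 °C; i-Pr3SiOSO2CF3, −78 → 0 °C
Reagents that add atoms: tert-butyl hydroperoxide, CC(C)(C)OO; triisopropylsilyl trifluoromethanesulfonate, CC(C)[Si](C(C)C)(C(C)C)OS(=O)(=O)C(F)(F)F
Why: Deprotonation of the terminal alkyne, oxygen transfer from lithium tert-butyl peroxide to the acetylide carbon (oxidation of an acetylide to an ynolate) and O-silylation of the ynolate by the bulky silyl triflate give the siloxyalkyne; the stereocentres are remote from the anionic site.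

Step 15
Reactants: 12 3-benzyloxy-4-(penta-O-benzylepicatechin-4β-yl)cyclobut-2-en-1-one, 25 (4R,5S)-4-(benzyloxy)-5-[3,4-bis(benzyloxy)phenyl]-5-(triethylsilyloxy)-1-(triisopropylsilyloxy)pent-1-yne
Product: 30 2-(penta-O-benzylepicatechin-4β-yl)-3-benzyloxy-5-(triisopropylsilyloxy)-6-[(2R,3S)-2-benzyloxy-3-(3,4-dibenzyloxyphenyl)-3-(triethylsilyloxy)propyl]phenol, via vinylketene 26 (not isolated), via vinylcyclobutenone 27 (not isolated), via dienylketene 28 (not isolated), via cyclohexadienone 29 (not isolated)
Conditions: 12 (1.0 equiv), 25 (1.2 equiv), degassed toluene, 80 °C, then 110 °C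
Reagents that add atoms: none
Why: Heating opens 12 by four-electron electrocyclic ring opening, the flavanyl group rotating outward, to the vinylketene 26. Its electrophilic carbonyl carbon bonds to the alkyne carbon of 25 remote from oxygen and its α-carbon to the siloxy-bearing carbon ([2+2] cycloaddition) to give 27; this polarity match is the only regiochemical decision of the step. 27 opens again to the (Z)-dienylketene 28, which closes ring A of the middle unit by six-electron electrocyclisation to 29, and tautomerisation gives the phenol 30. The net new bonds are C8a–C4a and C5–C6, the ketene carbonyl becomes the single free phenol O1 between C8 and C4a, and O7 and O5 carry benzyl and silyl, so the interflavan bond is necessarily at C8 and only O1 is free for the later pyran closure. The closest known reaction is the Danheiser benzannulation of cyclobutenones with siloxyalkynes to resorcinol monosilyl ethers. No stereocentre is formed, and the existing ones in both partners are remote from the reacting π-system under neutral, aprotic conditions. The step needs the [2+2] addition to outrun ketene dimerisation and acylation of the product phenol; the slight excess of 25 and the crowding around the new phenol should secure this.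

Step 16
Reactants: 30 hub phenol
Product: 31 2-(penta-O-benzylepicatechin-4β-yl)-3-benzyloxy-5-(triisopropylsilyloxy)-6-[(2R,3S)-2-benzyloxy-3-(3,4-dibenzyloxyphenyl)-3-hydroxypropyl]phenol
Conditions: HF·pyridine, pyridine, THF, 0 °C
Reagents that add atoms: none
Why: Buffered HF·pyridine cleaves the alkyl triethylsilyl ether much faster than the hindered aryl triisopropylsilyl ether and is not acidic enough to ionise the electron-rich benzylic carbinol.

Step 17
Reactants: 31 phenol–alcohol
Product: 32 penta-O-benzylepicatechin-(4β→8)-[3,7,3',4'-tetra-O-benzyl-5-O-(triisopropylsilyl)epicatechin]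
Conditions: PPh3, diisopropyl azodicarboxylate, toluene, 0 °C → rt
Reagents that add atoms: none
Why: Mitsunobu etherification: the benzylic hydroxyl is activated as its alkoxyphosphonium ion and displaced intramolecularly (6-exo-tet) by the only free phenol, O1, with inversion at C2, which converts the anti chain into the 2,3-cis pyran of an epicatechin unit.

Step 18
Reactants: 32 silyl-protected dimer
Product: 34 deca-O-benzyl-epicatechin-(4β→8)-epicatechin, via C5 phenoxide 33 (not isolated)
Conditions: Bu4NF, THF, 0 °C; then BnBr, rt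
Reagents that add atoms: benzyl bromide, BrCc1ccccc1
Why: Fluoride cleaves the aryl silyl ether and the resulting tetrabutylammonium phenoxide is benzylated in the same flask (Williamson etherification), so that ring A of the middle unit carries the ether groups of a normal epicatechin electrophile.

Step 19
Reactants: 34 deca-O-benzyl-epicatechin-(4β→8)-epicatechin
Product: 35 penta-O-benzylepicatechin-(4β→8)-[4β-(2-ethoxyethoxy)-penta-O-benzylepicatechin]
Conditions: DDQ, 2-ethoxyethanol, CH2Cl2, 0 °C → rt
Reagents that add atoms: 2-ethoxyethanol, CCOCCO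
Why: Oxidative benzylic etherification as in step 3: the only CH2 group benzylic to a dioxygenated ring is C4 of the lower half, whose axial hydrogen is aligned with ring A, whereas the C4–H of the upper half lies close to the plane of both flanking arenes; capture anti to C3–OBn gives the 4β ether.

Step 20
Reactants: 35 4β-(2-ethoxyethoxy) dimer
Product: 36 penta-O-benzylepicatechin-(4β→8)-[4β-(benzylthio)-penta-O-benzylepicatechin]
Conditions: BnSH, BF3·OEt2, CH2Cl2, −78 → −40 °C
Reagents that add atoms: phenylmethanethiol, SCc1ccccc1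
Why: Lewis-acid ionisation of the chelating 2-ethoxyethoxy group and capture of the C4 cation by the soft thiol anti to C3–OBn; the thioether is not re-ionised by BF3·OEt2 at low temperature, so the exchange should go to completion.

Step 21
Reactants: 37 (+)-epicatechin
Product: 38 5,7,3',4'-tetra-O-benzyl-(+)-epicatechin
Conditions: BnBr, K2CO3, DMF, 0 °C → rt
Reagents that add atoms: benzyl bromide, BrCc1ccccc1
Why: Williamson etherification of the four phenols, as in step 1, in the mirror-image series.

Step 22
Reactants: 38 5,7,3',4'-tetra-O-benzyl-(+)-epicatechin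
Product: 39 3,5,7,3',4'-penta-O-benzyl-(+)-epicatechin
Conditions: NaH, BnBr, Bu4NI (cat.), DMF, 0 °C → rt
Reagents that add atoms: benzyl bromide, BrCc1ccccc1
Why: Williamson etherification of the secondary alcohol, as in step 2.

Step 23
Reactants: 39 3,5,7,3',4'-penta-O-benzyl-(+)-epicatechin
Product: 40 (2S,3S,4R)-penta-O-benzyl-(+)-epicatechin-4-ol (4-OH trans to 3-OBn)
Conditions: DDQ, CH2Cl2/H2O, rt
Reagents that add atoms: water, O
Why: The same oxidative C4 functionalisation as in step 3 with water as the nucleophile; the hydroxyl enters anti to C3–OBn, and its configuration is of no consequence because C4 is oxidised next.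

Step 24
Reactants: 40 trans-4-ol
Product: 41 (2S,3R)-3,5,7-tris(benzyloxy)-2-[3,4-bis(benzyloxy)phenyl]chroman-4-one (2,3-cis)
Conditions: Dess–Martin periodinane, pyridine, CH2Cl2, 0 °C → rt
Reagents that add atoms: none
Why: Dess–Martin oxidation of the benzylic alcohol under buffered, non-enolising conditions, so that the C3 stereocentre next to the new carbonyl is kept.

Step 25
Reactants: 41 flavan-4-one
Product: 42 (2S,3S,4S)-3,5,7-tris(benzyloxy)-2-[3,4-bis(benzyloxy)phenyl]chroman-4-ol (2,3-cis-3,4-cis)
Conditions: LiBH(s-Bu)3, THF, −78 °C; aq. NH4Cl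
Reagents that add atoms: none
Why: Diastereoselective ketone reduction: the axial C3–OBn blocks one face of the C4 carbonyl and hydride is delivered anti to it, which places the new hydroxyl cis to both C3–OBn and the C2 aryl group; the aprotic medium at −78 °C avoids base-induced opening of ring C.

Step 26
Reactants: 36 4β-(benzylthio) dimer, 42 all-cis 4-ol
Product: 43 pentadeca-O-benzyl trimer, penta-O-benzylepicatechin-(4β→8)-penta-O-benzylepicatechin-(4β→O→4)-[(2S,3S,4S)-penta-O-benzylflavan-3,4-diol]
Conditions: 36 (1.0 equiv), 42 (2 equiv), AgOSO2CF3, 2,6-di-tert-butyl-4-methylpyridine, 4 Å molecular sieves, CH2Cl2, −40 → 0 °C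
Reagents that add atoms: none
Why: The thiophilic silver ion removes the quasi-axial 4β-benzylthio group irreversibly as silver thiolate, and the C4 cation is captured anti to C3–OBn by the hydroxyl of 42, which is kinetically far more nucleophilic than the alkoxyarene carbons. The hindered pyridine takes up the proton, so no acid remains to re-ionise the product and divert it to carbon alkylation. The C4–O bond of 42 is quasi-equatorial and is not broken, so its all-cis array is carried over unchanged.

Step 27
Reactants: 43 pentadeca-O-benzyl trimer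
Product: 44 target, epicatechin-(4β→8)-epicatechin-(4β→O→4)-[(2S,3S,4S)-2,3-cis-3,4-cis-flavan-3,4-diol]
Conditions: H2 (1 atm), Pd(OH)2/C, THF/MeOH/H2O, rt
Reagents that add atoms: none
Why: Hydrogenolysis of the fifteen benzyl ethers in neutral medium; the central C4–O–C4 ether is a hindered secondary dialkyl ether and should be cleaved much more slowly than primary benzyl ethers, provided no acid is present and the reaction is stopped when hydrogen uptake ends.

## Compound list

1 | (−)-epicatechin, (2R,3R) | Oc1cc(O)c2c(c1)O[C@H](c1ccc(O)c(O)c1)[C@H](O)C2 | starting material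
2 | 5,7,3',4'-tetra-O-benzyl-(−)-epicatechin | O(Cc9ccccc9)c1cc(OCc9ccccc9)c2c(c1)O[C@H](c1ccc(OCc9ccccc9)c(OCc9ccccc9)c1)[C@H](O)C2 | intermediate
3 | 3,5,7,3',4'-penta-O-benzyl-(−)-epicatechin | O(Cc9ccccc9)c1cc(OCc9ccccc9)c2c(c1)O[C@H](c1ccc(OCc9ccccc9)c(OCc9ccccc9)c1)[C@H](OCc9ccccc9)C2 | intermediate
4 | 4β-(2-ethoxyethoxy)-penta-O-benzylepicatechin, C4–O trans to C3–OBn | O(Cc9ccccc9)c1cc(OCc9ccccc9)c2c(c1)O[C@H](c1ccc(OCc9ccccc9)c(OCc9ccccc9)c1)[C@H](OCc9ccccc9)[C@H]2OCCOCC | intermediate
5 | 1-(tert-butyldimethylsilyloxy)-1-methoxyethene | C=C(OC)O[Si](C)(C)C(C)(C)C | starting material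
6 | methyl 2-(penta-O-benzylepicatechin-4β-yl)acetate | O(Cc9ccccc9)c1cc(OCc9ccccc9)c2c(c1)O[C@H](c1ccc(OCc9ccccc9)c(OCc9ccccc9)c1)[C@H](OCc9ccccc9)[C@H]2CC(=O)OC | intermediate
7 | 2-(penta-O-benzylepicatechin-4β-yl)acetic acid | O(Cc9ccccc9)c1cc(OCc9ccccc9)c2c(c1)O[C@H](c1ccc(OCc9ccccc9)c(OCc9ccccc9)c1)[C@H](OCc9ccccc9)[C@H]2CC(=O)O | intermediate
8 | ethoxyacetylene | C#COCC | starting material
9 | 2-(penta-O-benzylepicatechin-4β-yl)acetyl chloride | O(Cc9ccccc9)c1cc(OCc9ccccc9)c2c(c1)O[C@H](c1ccc(OCc9ccccc9)c(OCc9ccccc9)c1)[C@H](OCc9ccccc9)[C@H]2CC(=O)Cl | intermediate (not isolated)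
10 | (penta-O-benzylepicatechin-4β-yl)ketene | O(Cc9ccccc9)c1cc(OCc9ccccc9)c2c(c1)O[C@H](c1ccc(OCc9ccccc9)c(OCc9ccccc9)c1)[C@H](OCc9ccccc9)[C@H]2C=C=O | intermediate (not isolated)
11 | 3-ethoxy-4-(penta-O-benzylepicatechin-4β-yl)cyclobut-2-en-1-one, both epimers at ring C4 | O(Cc9ccccc9)c1cc(OCc9ccccc9)c2c(c1)O[C@H](c1ccc(OCc9ccccc9)c(OCc9ccccc9)c1)[C@H](OCc9ccccc9)[C@H]2C1C(=O)C=C1OCC | intermediate
12 | 3-benzyloxy-4-(penta-O-benzylepicatechin-4β-yl)cyclobut-2-en-1-one, both epimers at ring C4 | O(Cc9ccccc9)c1cc(OCc9ccccc9)c2c(c1)O[C@H](c1ccc(OCc9ccccc9)c(OCc9ccccc9)c1)[C@H](OCc9ccccc9)[C@H]2C1C(=O)C=C1OCc9ccccc9 | intermediate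
13 | (S)-4-benzyloxazolidin-2-one | O=C1N[C@@H](Cc2ccccc2)CO1 | starting material
14 | (benzyloxy)acetyl chloride | O=C(Cl)COCc1ccccc1 | starting material
15 | (S)-4-benzyl-3-[(benzyloxy)acetyl]oxazolidin-2-one | O=C(COCc1ccccc1)N1[C@@H](Cc2ccccc2)COC1=O | intermediate
16 | propargyl bromide (3-bromoprop-1-yne) | C#CCBr | starting material
17 | (S)-4-benzyl-3-[(R)-2-(benzyloxy)pent-4-ynoyl]oxazolidin-2-one | C#CC[C@@H](OCc1ccccc1)C(=O)N1[C@@H](Cc2ccccc2)COC1=O | intermediate
18 | (R)-2-(benzyloxy)-N-methoxy-N-methylpent-4-ynamide | C#CC[C@@H](OCc1ccccc1)C(=O)N(C)OC | intermediate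
19 | 4-bromo-1,2-bis(benzyloxy)benzene | Brc1ccc(OCc2ccccc2)c(OCc2ccccc2)c1 | starting material
20 | 3,4-bis(benzyloxy)phenylmagnesium bromide | Br[Mg]c1ccc(OCc2ccccc2)c(OCc2ccccc2)c1 | intermediate (not isolated)
21 | (R)-2-(benzyloxy)-1-[3,4-bis(benzyloxy)phenyl]pent-4-yn-1-one | C#CC[C@@H](OCc1ccccc1)C(=O)c1ccc(OCc2ccccc2)c(OCc2ccccc2)c1 | intermediate
22 | (1S,2R)-2-(benzyloxy)-1-[3,4-bis(benzyloxy)phenyl]pent-4-yn-1-ol (anti) | C#CC[C@@H](OCc1ccccc1)[C@@H](O)c1ccc(OCc2ccccc2)c(OCc2ccccc2)c1 | intermediate
23 | triethylsilyl ether of 22 | C#CC[C@@H](OCc1ccccc1)[C@@H](O[Si](CC)(CC)CC)c1ccc(OCc2ccccc2)c(OCc2ccccc2)c1 | intermediate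
24 | lithium ynolate of 23 | [Li]OC#CC[C@@H](OCc1ccccc1)[C@@H](O[Si](CC)(CC)CC)c1ccc(OCc2ccccc2)c(OCc2ccccc2)c1 | intermediate (not isolated)
25 | (4R,5S)-4-(benzyloxy)-5-[3,4-bis(benzyloxy)phenyl]-5-(triethylsilyloxy)-1-(triisopropylsilyloxy)pent-1-yne | CC(C)[Si](C(C)C)(C(C)C)OC#CC[C@@H](OCc1ccccc1)[C@@H](O[Si](CC)(CC)CC)c1ccc(OCc2ccccc2)c(OCc2ccccc2)c1 | intermediate
26 | 3-benzyloxy-4-(penta-O-benzylepicatechin-4β-yl)buta-1,3-dien-1-one (vinylketene, flavanyl group outward) | O(Cc9ccccc9)c1cc(OCc9ccccc9)c2c(c1)O[C@H](c1ccc(OCc9ccccc9)c(OCc9ccccc9)c1)[C@H](OCc9ccccc9)[C@H]2/C=C(\OCc9ccccc9)/C=C=O | intermediate (not isolated)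
27 | 2-(chain)-3-(triisopropylsilyloxy)-4-[1-benzyloxy-2-(flavan-4β-yl)ethenyl]cyclobut-2-en-1-one, [2+2] adduct, both epimers at ring C4 | O(Cc9ccccc9)c1cc(OCc9ccccc9)c2c(c1)O[C@H](c1ccc(OCc9ccccc9)c(OCc9ccccc9)c1)[C@H](OCc9ccccc9)[C@H]2/C=C(\OCc9ccccc9)/C1C(=O)C(C[C@@H](OCc9ccccc9)[C@@H](O[Si](CC)(CC)CC)c3ccc(OCc9ccccc9)c(OCc9ccccc9)c3)=C1O[Si](C(C)C)(C(C)C)C(C)C | intermediate (not isolated)
28 | (Z)-dienylketene from ring opening of 27 | O(Cc9ccccc9)c1cc(OCc9ccccc9)c2c(c1)O[C@H](c1ccc(OCc9ccccc9)c(OCc9ccccc9)c1)[C@H](OCc9ccccc9)[C@H]2/C=C(\OCc9ccccc9)/C=C(/O[Si](C(C)C)(C(C)C)C(C)C)C(C[C@@H](OCc9ccccc9)[C@@H](O[Si](CC)(CC)CC)c3ccc(OCc9ccccc9)c(OCc9ccccc9)c3)=C=O | intermediate (not isolated)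
29 | cyclohexa-2,4-dien-1-one tautomer of 30, both epimers at the sp3 ring carbon | O(Cc9ccccc9)c1cc(OCc9ccccc9)c2c(c1)O[C@H](c1ccc(OCc9ccccc9)c(OCc9ccccc9)c1)[C@H](OCc9ccccc9)[C@H]2C1C(=O)C(C[C@@H](OCc9ccccc9)[C@@H](O[Si](CC)(CC)CC)c3ccc(OCc9ccccc9)c(OCc9ccccc9)c3)=C(O[Si](C(C)C)(C(C)C)C(C)C)C=C1OCc9ccccc9 | intermediate (not isolated)
30 | hub phenol, 2-(penta-O-benzylepicatechin-4β-yl)-3-benzyloxy-5-(triisopropylsilyloxy)-6-[(2R,3S)-2-benzyloxy-3-(3,4-dibenzyloxyphenyl)-3-(triethylsilyloxy)propyl]phenol | O(Cc9ccccc9)c1cc(OCc9ccccc9)c2c(c1)O[C@H](c1ccc(OCc9ccccc9)c(OCc9ccccc9)c1)[C@H](OCc9ccccc9)[C@H]2c1c(OCc9ccccc9)cc(O[Si](C(C)C)(C(C)C)C(C)C)c(C[C@@H](OCc9ccccc9)[C@@H](O[Si](CC)(CC)CC)c3ccc(OCc9ccccc9)c(OCc9ccccc9)c3)c1O | intermediate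
31 | phenol–alcohol, as 30 with a free (3S)-hydroxyl on the chain | O(Cc9ccccc9)c1cc(OCc9ccccc9)c2c(c1)O[C@H](c1ccc(OCc9ccccc9)c(OCc9ccccc9)c1)[C@H](OCc9ccccc9)[C@H]2c1c(OCc9ccccc9)cc(O[Si](C(C)C)(C(C)C)C(C)C)c(C[C@@H](OCc9ccccc9)[C@@H](O)c3ccc(OCc9ccccc9)c(OCc9ccccc9)c3)c1O | intermediate
32 | penta-O-benzylepicatechin-(4β→8)-[3,7,3',4'-tetra-O-benzyl-5-O-(triisopropylsilyl)epicatechin] | O(Cc9ccccc9)c1cc(OCc9ccccc9)c2c(c1)O[C@H](c1ccc(OCc9ccccc9)c(OCc9ccccc9)c1)[C@H](OCc9ccccc9)[C@H]2c1c(OCc9ccccc9)cc(O[Si](C(C)C)(C(C)C)C(C)C)c2c1O[C@H](c1ccc(OCc9ccccc9)c(OCc9ccccc9)c1)[C@H](OCc9ccccc9)C2 | intermediate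
33 | penta-O-benzylepicatechin-(4β→8)-(3,7,3',4'-tetra-O-benzylepicatechin), free 5-OH, formed as its tetrabutylammonium phenoxide | O(Cc9ccccc9)c1cc(OCc9ccccc9)c2c(c1)O[C@H](c1ccc(OCc9ccccc9)c(OCc9ccccc9)c1)[C@H](OCc9ccccc9)[C@H]2c1c(OCc9ccccc9)cc(O)c2c1O[C@H](c1ccc(OCc9ccccc9)c(OCc9ccccc9)c1)[C@H](OCc9ccccc9)C2 | intermediate (not isolated)
34 | deca-O-benzyl-epicatechin-(4β→8)-epicatechin | O(Cc9ccccc9)c1cc(OCc9ccccc9)c2c(c1)O[C@H](c1ccc(OCc9ccccc9)c(OCc9ccccc9)c1)[C@H](OCc9ccccc9)[C@H]2c1c(OCc9ccccc9)cc(OCc9ccccc9)c2c1O[C@H](c1ccc(OCc9ccccc9)c(OCc9ccccc9)c1)[C@H](OCc9ccccc9)C2 | intermediate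
35 | penta-O-benzylepicatechin-(4β→8)-[4β-(2-ethoxyethoxy)-penta-O-benzylepicatechin] | O(Cc9ccccc9)c1cc(OCc9ccccc9)c2c(c1)O[C@H](c1ccc(OCc9ccccc9)c(OCc9ccccc9)c1)[C@H](OCc9ccccc9)[C@H]2c1c(OCc9ccccc9)cc(OCc9ccccc9)c2c1O[C@H](c1ccc(OCc9ccccc9)c(OCc9ccccc9)c1)[C@H](OCc9ccccc9)[C@H]2OCCOCC | intermediate
36 | penta-O-benzylepicatechin-(4β→8)-[4β-(benzylthio)-penta-O-benzylepicatechin] | O(Cc9ccccc9)c1cc(OCc9ccccc9)c2c(c1)O[C@H](c1ccc(OCc9ccccc9)c(OCc9ccccc9)c1)[C@H](OCc9ccccc9)[C@H]2c1c(OCc9ccccc9)cc(OCc9ccccc9)c2c1O[C@H](c1ccc(OCc9ccccc9)c(OCc9ccccc9)c1)[C@H](OCc9ccccc9)[C@H]2SCc9ccccc9 | intermediate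
37 | (+)-epicatechin, (2S,3S) | Oc1cc(O)c2c(c1)O[C@@H](c1ccc(O)c(O)c1)[C@@H](O)C2 | starting material
38 | 5,7,3',4'-tetra-O-benzyl-(+)-epicatechin | O(Cc9ccccc9)c1cc(OCc9ccccc9)c2c(c1)O[C@@H](c1ccc(OCc9ccccc9)c(OCc9ccccc9)c1)[C@@H](O)C2 | intermediate
39 | 3,5,7,3',4'-penta-O-benzyl-(+)-epicatechin | O(Cc9ccccc9)c1cc(OCc9ccccc9)c2c(c1)O[C@@H](c1ccc(OCc9ccccc9)c(OCc9ccccc9)c1)[C@@H](OCc9ccccc9)C2 | intermediate
40 | (2S,3S,4R)-penta-O-benzyl-(+)-epicatechin-4-ol, 4-OH trans to 3-OBn | O(Cc9ccccc9)c1cc(OCc9ccccc9)c2c(c1)O[C@@H](c1ccc(OCc9ccccc9)c(OCc9ccccc9)c1)[C@@H](OCc9ccccc9)[C@@H]2O | intermediate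
41 | (2S,3R)-3,5,7-tris(benzyloxy)-2-[3,4-bis(benzyloxy)phenyl]chroman-4-one, 2,3-cis | O(Cc9ccccc9)c1cc(OCc9ccccc9)c2c(c1)O[C@@H](c1ccc(OCc9ccccc9)c(OCc9ccccc9)c1)[C@@H](OCc9ccccc9)C2=O | intermediate
42 | (2S,3S,4S)-3,5,7-tris(benzyloxy)-2-[3,4-bis(benzyloxy)phenyl]chroman-4-ol, 2,3-cis-3,4-cis | O(Cc9ccccc9)c1cc(OCc9ccccc9)c2c(c1)O[C@@H](c1ccc(OCc9ccccc9)c(OCc9ccccc9)c1)[C@@H](OCc9ccccc9)[C@H]2O | intermediate
43 | pentadeca-O-benzyl trimer | O(Cc9ccccc9)c1cc(OCc9ccccc9)c2c(c1)O[C@H](c1ccc(OCc9ccccc9)c(OCc9ccccc9)c1)[C@H](OCc9ccccc9)[C@H]2c1c(OCc9ccccc9)cc(OCc9ccccc9)c2c1O[C@H](c1ccc(OCc9ccccc9)c(OCc9ccccc9)c1)[C@H](OCc9ccccc9)[C@H]2O[C@H]1c2c(OCc9ccccc9)cc(OCc9ccccc9)cc2O[C@@H](c2ccc(OCc9ccccc9)c(OCc9ccccc9)c2)[C@H]1OCc9ccccc9 | intermediate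
44 | target CNP0310719.1 | Oc1cc(O)c2c(c1)O[C@H](c1ccc(O)c(O)c1)[C@H](O)[C@H]2c1c(O)cc(O)c2c1O[C@H](c1ccc(O)c(O)c1)[C@H](O)[C@H]2O[C@H]1c2c(O)cc(O)cc2O[C@@H](c2ccc(O)c(O)c2)[C@H]1O | target

## Step count and least certain steps

Total step count: 27. Longest linear sequence: 15 steps (steps 1–7, 15–20, 26 and 27); the alkyne branch (steps 8–14, then 15–20, 26 and 27) is equally long.

Step 15 (key step). The most likely failure is that the vinylketene 26 is consumed by dimerisation or by acylating the product phenol faster than it adds to 25, because the bulky flavanyl group slows the [2+2] step, or that the sequence stalls at 27. The fallback makes the C4–C8 bond by ionic chemistry instead of ring construction. 4 is ionised with Me3SiOSO2CF3 at −78 °C in CH2Cl2 in the presence of an excess of 3, whose C8 attacks the cation anti to C3–OBn (Friedel–Crafts alkylation); the C6-linked isomer would be removed by chromatography. This sets out from 3 and 4 and comes back to the route at 34; no new compound is needed.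

Step 26. The most likely failure is slow ionisation of the thioether, so that traces of acid accumulate, the first-formed ether is re-ionised and carbon alkylation of ring A of 42 takes over. The fallback changes the electrophile and its mode of activation and sets out from 34. DDQ in wet CH2Cl2 should give the dimeric 4β-alcohol F1. Cl3CCN with catalytic DBU converts it into its trichloroacetimidate F2. F2 is coupled with 42 using 0.05 equivalents of Me3SiOSO2CF3 at −78 °C, quenched at once with Et3N. The fallback comes back to the route at 43.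

Step 19. The most likely failure is loss of site selectivity in the hydride abstraction (attack at the doubly benzylic C4–H of the upper half) or further oxidation of the product. The fallback raises the oxidation level through the phenol instead of the C–H bond and sets out from 32. Bu4NF gives 33, now isolated. Ag2O in CH2Cl2/2-ethoxyethanol oxidises the phenol to the ortho-quinone methide F3 (C5=O, C4a=C4). The alcohol adds to F3 at C4 anti to C3–OBn and gives the 5-hydroxy 4β-(2-ethoxyethoxy) dimer F4. Benzylation (BnBr, K2CO3, DMF) comes back to the route at 35.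

Step 17. The most likely failure is partial ionisation of the activated, electron-rich benzylic alcohol, which erodes the inversion and gives the 2,3-trans isomer, or elimination when the crowded phenol is slow to attack. The fallback closes the pyran at the O1–C8a bond with retention at C2 and sets out from 31.
- MnO2 oxidises the benzylic carbinol to the aryl ketone F5.
- Reduction under non-chelating conditions with LiBH(s-Bu)3 in THF at −78 °C (hydride anti to the C–OBn bond) should give the C2-epimeric alcohol F6.
- PhNTf2 and Cs2CO3 convert the phenol selectively into the aryl triflate F7.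
- Palladium-catalysed intramolecular aryl ether formation then gives 32: Pd(OAc)2 (divalent palladium, reduced in the flask), a bulky biaryl di-tert-butylphosphine, Cs2CO3, toluene, 80 °C. The triflate adds oxidatively to zerovalent palladium, and C–O reductive elimination follows.

The fallback comes back to the route at 32.

Step 7. The most likely failure is hydrolysis of the vinylogous ester to the cyclobutane-1,3-dione, or migration of the double bond toward the substituted carbon during the exchange, which would change the regiochemistry of step 15. The fallback brings the benzyloxy group in with the alkyne and sets out from 7. Trichloroethylene and benzyl alcohol with KH give benzyl (E)-1,2-dichlorovinyl ether F8. Two equivalents of n-BuLi at −78 °C followed by methanol give benzyloxyacetylene F9, which is used cold. The ketene 10, generated from 7 through 9 as in step 6, adds to F9 in the same [2+2] manner. The fallback comes back to the route at 12.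

## Further compounds

F0 | step 15 | none | none
F1 | step 26 | penta-O-benzylepicatechin-(4β→8)-(penta-O-benzylepicatechin-4β-ol) | O(Cc9ccccc9)c1cc(OCc9ccccc9)c2c(c1)O[C@H](c1ccc(OCc9ccccc9)c(OCc9ccccc9)c1)[C@H](OCc9ccccc9)[C@H]2c1c(OCc9ccccc9)cc(OCc9ccccc9)c2c1O[C@H](c1ccc(OCc9ccccc9)c(OCc9ccccc9)c1)[C@H](OCc9ccccc9)[C@H]2O
F2 | step 26 | 4β-O-trichloroacetimidate of F1 | O(Cc9ccccc9)c1cc(OCc9ccccc9)c2c(c1)O[C@H](c1ccc(OCc9ccccc9)c(OCc9ccccc9)c1)[C@H](OCc9ccccc9)[C@H]2c1c(OCc9ccccc9)cc(OCc9ccccc9)c2c1O[C@H](c1ccc(OCc9ccccc9)c(OCc9ccccc9)c1)[C@H](OCc9ccccc9)[C@H]2OC(=N)C(Cl)(Cl)Cl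
F3 | step 19 | ortho-quinone methide of 33 (C5=O, C4a=C4) | O(Cc9ccccc9)c1cc(OCc9ccccc9)c2c(c1)O[C@H](c1ccc(OCc9ccccc9)c(OCc9ccccc9)c1)[C@H](OCc9ccccc9)[C@H]2C1=C2O[C@H](c4ccc(OCc9ccccc9)c(OCc9ccccc9)c4)[C@H](OCc9ccccc9)C=C2C(=O)C=C1OCc9ccccc9
F4 | step 19 | penta-O-benzylepicatechin-(4β→8)-[4β-(2-ethoxyethoxy)-3,7,3',4'-tetra-O-benzylepicatechin], free 5-OH | O(Cc9ccccc9)c1cc(OCc9ccccc9)c2c(c1)O[C@H](c1ccc(OCc9ccccc9)c(OCc9ccccc9)c1)[C@H](OCc9ccccc9)[C@H]2c1c(OCc9ccccc9)cc(O)c2c1O[C@H](c1ccc(OCc9ccccc9)c(OCc9ccccc9)c1)[C@H](OCc9ccccc9)[C@H]2OCCOCC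
F5 | step 17 | aryl ketone from 31 (chain C3 carbonyl) | O(Cc9ccccc9)c1cc(OCc9ccccc9)c2c(c1)O[C@H](c1ccc(OCc9ccccc9)c(OCc9ccccc9)c1)[C@H](OCc9ccccc9)[C@H]2c1c(OCc9ccccc9)cc(O[Si](C(C)C)(C(C)C)C(C)C)c(C[C@@H](OCc9ccccc9)C(=O)c3ccc(OCc9ccccc9)c(OCc9ccccc9)c3)c1O
F6 | step 17 | C2-epimeric alcohol of 31, (2R,3R) chain | O(Cc9ccccc9)c1cc(OCc9ccccc9)c2c(c1)O[C@H](c1ccc(OCc9ccccc9)c(OCc9ccccc9)c1)[C@H](OCc9ccccc9)[C@H]2c1c(OCc9ccccc9)cc(O[Si](C(C)C)(C(C)C)C(C)C)c(C[C@@H](OCc9ccccc9)[C@H](O)c3ccc(OCc9ccccc9)c(OCc9ccccc9)c3)c1O
F7 | step 17 | aryl triflate of F6 | O(Cc9ccccc9)c1cc(OCc9ccccc9)c2c(c1)O[C@H](c1ccc(OCc9ccccc9)c(OCc9ccccc9)c1)[C@H](OCc9ccccc9)[C@H]2c1c(OCc9ccccc9)cc(O[Si](C(C)C)(C(C)C)C(C)C)c(C[C@@H](OCc9ccccc9)[C@H](O)c3ccc(OCc9ccccc9)c(OCc9ccccc9)c3)c1OS(=O)(=O)C(F)(F)F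
F8 | step 7 | benzyl (E)-1,2-dichlorovinyl ether | Cl/C=C(/Cl)OCc1ccccc1
F9 | step 7 | benzyloxyacetylene | C#COCc1ccccc1
A1 | alternative 1 | deca-O-benzyl-epicatechin-(4β→8)-epicatechin (identical with 34) | O(Cc9ccccc9)c1cc(OCc9ccccc9)c2c(c1)O[C@H](c1ccc(OCc9ccccc9)c(OCc9ccccc9)c1)[C@H](OCc9ccccc9)[C@H]2c1c(OCc9ccccc9)cc(OCc9ccccc9)c2c1O[C@H](c1ccc(OCc9ccccc9)c(OCc9ccccc9)c1)[C@H](OCc9ccccc9)C2
A2 | alternative 1 | benzylic carbinol on C8 of penta-O-benzylepicatechin with open chain and 3,5-dibenzyloxyphenyl ether, carbinol epimers | O(Cc9ccccc9)c1cc(OCc9ccccc9)cc(c1)O[C@H](c1ccc(OCc9ccccc9)c(OCc9ccccc9)c1)[C@H](OCc9ccccc9)C(O)c1c(OCc9ccccc9)cc(OCc9ccccc9)c2c1O[C@H](c1ccc(OCc9ccccc9)c(OCc9ccccc9)c1)[C@H](OCc9ccccc9)C2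
A3 | alternative 2 | 4-(dimer-4β-yloxy)-2-aryl-5,7-bis(benzyloxy)-2H-chromene | O(Cc9ccccc9)c1cc(OCc9ccccc9)c2c(c1)O[C@H](c1ccc(OCc9ccccc9)c(OCc9ccccc9)c1)[C@H](OCc9ccccc9)[C@H]2c1c(OCc9ccccc9)cc(OCc9ccccc9)c2c1O[C@H](c1ccc(OCc9ccccc9)c(OCc9ccccc9)c1)[C@H](OCc9ccccc9)[C@H]2OC1=C[C@H](c4ccc(OCc9ccccc9)c(OCc9ccccc9)c4)Oc3cc(OCc9ccccc9)cc(OCc9ccccc9)c13
A4 | alternative 2 | dimer-4β-yl 2-[(1-arylallyl)oxy]-4,6-bis(benzyloxy)benzoate | O(Cc9ccccc9)c1cc(OCc9ccccc9)c2c(c1)O[C@H](c1ccc(OCc9ccccc9)c(OCc9ccccc9)c1)[C@H](OCc9ccccc9)[C@H]2c1c(OCc9ccccc9)cc(OCc9ccccc9)c2c1O[C@H](c1ccc(OCc9ccccc9)c(OCc9ccccc9)c1)[C@H](OCc9ccccc9)[C@H]2OC(=O)c1c(OCc9ccccc9)cc(OCc9ccccc9)cc1O[C@H](C=C)c4ccc(OCc9ccccc9)c(OCc9ccccc9)c4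
A5 | alternative 3 | nona-O-benzyl epicatechin-(4β→8)-(2,3-cis-flavan-3,4-diol), C4 epimers | O(Cc9ccccc9)c1cc(OCc9ccccc9)c2c(c1)O[C@H](c1ccc(OCc9ccccc9)c(OCc9ccccc9)c1)[C@H](OCc9ccccc9)[C@H]2c1c(OCc9ccccc9)cc(OCc9ccccc9)c2c1O[C@H](c1ccc(OCc9ccccc9)c(OCc9ccccc9)c1)[C@H](O)C2O
A6 | alternative 3 | 2-(penta-O-benzylepicatechin-4β-yl)-3,5-bis(benzyloxy)phenol | O(Cc9ccccc9)c1cc(OCc9ccccc9)c2c(c1)O[C@H](c1ccc(OCc9ccccc9)c(OCc9ccccc9)c1)[C@H](OCc9ccccc9)[C@H]2c1c(OCc9ccccc9)cc(OCc9ccccc9)cc1O
A7 | alternative 3 | cis-3-[3,4-bis(benzyloxy)phenyl]oxirane-2-carbaldehyde | O=C[C@H]1O[C@H]1c1ccc(OCc9ccccc9)c(OCc9ccccc9)c1
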